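**Plan**

- Retrosynthesis: the 4-methoxybenzoate C–O bond is cut first. The ring is then opened at C1–C2 together with the C3–CH3 bond, which leads back to an open-chain epoxy ynal. That chain is cut at the epoxide C–O bonds, at C10–C11 (nitrile alkylation), at C5–C6 (sp2–sp3 coupling) and at C7–CH3 (carbometalation).
- Forward: the chain C2–C11 is joined in three C–C bond-forming steps, the epoxide is put on and C1 is brought to the aldehyde level. The only carbocycle, the eleven-membered ring, closes in step 7. A C1 oxidation/reduction pair and the esterification finish the route.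
- Enabling feature: in the eleven-membered ring the carbinol carbon C1 sits on the hydrogen-bearing alkene carbon C2, and the C3 methyl is cis to C1. This is the imprint of a syn addition of an aldehyde carbon and a methyl group across a terminal alkyne C2≡C3. C11 is fully substituted, so the aldehyde cannot enolise.
- Stereochemistry: C6 and C7 come from Shi epoxidation of an E-alkene whose geometry comes from syn carboalumination. The E ring alkene comes from the nickelacycle. C1 (S) comes from a reagent-controlled Corey–Bakshi–Shibata reduction.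

Key step: step 7

Remark on numbering: ring atoms are numbered C1 (carbinol), C2=C3 (CH3 on C3), C4, C5, C6 (epoxide CH), C7 (epoxide carbon with CH3), C8, C9, C10, C11 (C(CH3)2, bonded to C1). In the systematic bicyclo[9.1.0] names, C1 of this numbering is locant 6, and C6 and C7 are locants 1 and 11.

**Step 1**
Reactants: 1 5-chloropent-1-yne
Product: 3 (E)-5-chloro-1-iodo-2-methylpent-1-ene, via alkenyldimethylalane 2 (not isolated)
Conditions: Me3Al, Cp2ZrCl2 (25 mol %), CH2Cl2, 0 → 23 °C; then I2, THF, −30 → 0 °C
Reagents that add atoms: trimethylaluminium C[Al](C)C; iodine II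
Why: Negishi carboalumination adds methyl and aluminium syn across the terminal alkyne (methyl to the internal carbon), and iodinolysis with retention should give the E-iodoalkene that later fixes the trans relationship at C6/C7; the primary chloride is inert.

**Step 2**
Reactants: 3 (E)-5-chloro-1-iodo-2-methylpent-1-ene; 4 (4-bromobut-1-yn-1-yl)trimethylsilane
Product: 6 (E)-(9-chloro-6-methylnon-5-en-1-yn-1-yl)trimethylsilane, via homopropargylzinc bromide 5 (not isolated)
Conditions: 4, Zn dust, LiCl, THF, 50 °C; then 3, Pd(PPh3)4 (5 mol %), THF, 23 → 45 °C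
Reagents that add atoms: none
Why: Negishi sp2–sp3 cross-coupling of the alkenyl iodide with the primary alkylzinc halide should join C5 to C6 with retention of the E geometry, while the alkyl chloride and the silylalkyne are spectators.

**Step 3**
Reactants: 6 (E)-(9-chloro-6-methylnon-5-en-1-yn-1-yl)trimethylsilane; 7 isobutyronitrile
Product: 9 (E)-2,2,6-trimethyl-11-(trimethylsilyl)undec-6-en-10-ynenitrile, via lithiated isobutyronitrile 8 (not isolated)
Conditions: 7, LDA (i-Pr2NLi), THF, −78 °C; then 6, DMPU, −78 → 40 °C
Reagents that add atoms: none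
Why: SN2 alkylation of the nitrile-stabilised tertiary carbanion by the primary chloride (nitrile anion alkylation) should build the quaternary C11, the silyl group keeping the alkyne C–H away from the base.

**Step 4**
Reactants: 9 (E)-2,2,6-trimethyl-11-(trimethylsilyl)undec-6-en-10-ynenitrile
Product: 10 2,2-dimethyl-5-{(2R,3R)-2-methyl-3-[4-(trimethylsilyl)but-3-yn-1-yl]oxiran-2-yl}pentanenitrile
Conditions: D-fructose-derived Shi ketone (30 mol %), Oxone (2KHSO5·KHSO4·K2SO4), K2CO3, Bu4NHSO4, MeCN/CH2(OMe)2, aq. Na2B4O7–Na2EDTA buffer, 0 °C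
Reagents that add atoms: Oxone, active component potassium peroxymonosulfate [K+].[O-]S(=O)(=O)OO
Why: Shi asymmetric epoxidation sets C6 and C7 together, since syn oxygen transfer to the E-alkene fixes the trans relationship and the spiro transition state of the D-fructose-derived dioxirane should select the face that gives the (R,R)-epoxide; the nitrile and the silylalkyne are inert to the dioxirane.

**Step 5**
Reactants: 10 2,2-dimethyl-5-{(2R,3R)-2-methyl-3-[4-(trimethylsilyl)but-3-yn-1-yl]oxiran-2-yl}pentanenitrile
Product: 11 5-[(2R,3R)-3-(but-3-yn-1-yl)-2-methyloxiran-2-yl]-2,2-dimethylpentanenitrile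
Conditions: K2CO3, MeOH, 23 °C
Reagents that add atoms: none
Why: Base-mediated methanolysis of the alkynyl C–Si bond (protodesilylation) should free the terminal alkyne without touching the trisubstituted epoxide or the nitrile.

**Step 6**
Reactants: 11 5-[(2R,3R)-3-(but-3-yn-1-yl)-2-methyloxiran-2-yl]-2,2-dimethylpentanenitrile
Product: 13 5-[(2R,3R)-3-(but-3-yn-1-yl)-2-methyloxiran-2-yl]-2,2-dimethylpentanal, via N-aluminoimine 12 (not isolated)
Conditions: i-Bu2AlH, CH2Cl2, −78 °C; then aq. Rochelle salt (KNaC4H4O6), 23 °C
Reagents that add atoms: water O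
Why: Partial reduction of a nitrile with i-Bu2AlH stops at the N-aluminoimine, which hydrolyses to the aldehyde on work-up, and at −78 °C the trisubstituted epoxide and the terminal alkyne should not react.

**Step 7**
Reactants: 13 5-[(2R,3R)-3-(but-3-yn-1-yl)-2-methyloxiran-2-yl]-2,2-dimethylpentanal
Product: 15 (1R,4E,11R)-4,7,7,11-tetramethyl-12-oxabicyclo[9.1.0]dodec-4-en-6-ol (both C6 epimers), via methylzinc alkoxide 14 (not isolated)
Conditions: Ni(cod)2 (bis(1,5-cyclooctadiene)nickel, 20 mol %), IMes (1,3-dimesitylimidazol-2-ylidene, 20 mol %), Me2Zn (3 equiv), toluene, 13 added over 10 h to 0.003 M, 23 → 45 °C; then H2O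
Reagents that add atoms: dimethylzinc C[Zn]C
Why: Proposed new method: zerovalent nickel should bind the aldehyde and the terminal alkyne of 13 and couple them oxidatively to an oxanickelacyclopentene in which C1 is bonded to the terminal alkyne carbon C2 and nickel sits on C3; transmetalation with Me2Zn (zinc to oxygen, methyl to nickel) and C–C reductive elimination then place the methyl on C3 with retention, so the methyl is cis to C1 and the ring alkene is E. The closest known reaction types are the nickel-catalysed alkylative cyclization of ynals with organozincs, shown for five- and six-membered rings closed in the exo sense, and the nickel-catalysed reductive macrocyclization of ynals with silanes or Et3B in the endo sense; their combination on an eleven-membered ring has no precedent. The eleven-membered carbocycle closes in the endo-dig mode (11-endo), the alternative exo closure at C3 leading to a ten-membered ring with an exocyclic alkene. The new stereocenter C1 forms under the influence of the remote C6/C7 epoxide and the ring conformation only, so no control is claimed and both epimers are carried on to converge in steps 8 and 9. The step needs regioselectivity for C2 over C3, which the unsubstituted alkyne terminus and the compact carbene ligand should secure, and ring closure over oligomerization, which slow addition at high dilution should secure. It also needs the epoxide and the aldehyde to survive the organozinc, which the weak Lewis acidity of salt-free Me2Zn, the trisubstituted epoxide and the non-enolisable neopentyl aldehyde should ensure.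

**Step 8**
Reactants: 15 (1R,4E,11R)-4,7,7,11-tetramethyl-12-oxabicyclo[9.1.0]dodec-4-en-6-ol (both C6 epimers)
Product: 16 (1R,4E,11R)-4,7,7,11-tetramethyl-12-oxabicyclo[9.1.0]dodec-4-en-6-one
Conditions: Dess–Martin periodinane, NaHCO3, CH2Cl2, 0 → 23 °C
Reagents that add atoms: none
Why: Buffered Dess–Martin oxidation of the allylic alcohol should converge both C1 epimers on one enone and leave the acid-sensitive epoxide and the E-alkene intact.

**Step 9**
Reactants: 16 (1R,4E,11R)-4,7,7,11-tetramethyl-12-oxabicyclo[9.1.0]dodec-4-en-6-one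
Product: 18 (1R,4E,6S,11R)-4,7,7,11-tetramethyl-12-oxabicyclo[9.1.0]dodec-4-en-6-ol, via catecholborate ester 17 (not isolated)
Conditions: (R)-2-methyl-CBS-oxazaborolidine (0.5 equiv), catecholborane, toluene, −78 °C; then H2O
Reagents that add atoms: none
Why: In the Corey–Bakshi–Shibata reduction the oxazaborolidine binds the ketone anti to the larger flanking group, here taken to be the fully substituted C11, so the (R)-catalyst should deliver hydride 1,2 to the face that gives the (S)-carbinol at C1 by reagent control.

**Step 10**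
Reactants: 18 (1R,4E,6S,11R)-4,7,7,11-tetramethyl-12-oxabicyclo[9.1.0]dodec-4-en-6-ol; 19 4-methoxybenzoyl chloride
Product: 20 (1R,4E,6S,11R)-4,7,7,11-tetramethyl-12-oxabicyclo[9.1.0]dodec-4-en-6-yl 4-methoxybenzoate
Conditions: 19, Et3N, DMAP, CH2Cl2, 23 °C
Reagents that add atoms: none
Why: DMAP-catalysed acylation through the N-acylpyridinium ion should esterify the hindered secondary allylic alcohol at oxygen, with retention at C1 and without touching the epoxide.

**Compound list**

1 | 5-chloropent-1-yne | ClCCCC#C | starting material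
2 | (E)-(5-chloro-2-methylpent-1-en-1-yl)dimethylalane | ClCCC/C(C)=C/[Al](C)C | intermediate
3 | (E)-5-chloro-1-iodo-2-methylpent-1-ene | ClCCC/C(C)=C/I | intermediate
4 | (4-bromobut-1-yn-1-yl)trimethylsilane | BrCCC#C[Si](C)(C)C | starting material
5 | [4-(trimethylsilyl)but-3-yn-1-yl]zinc bromide | Br[Zn]CCC#C[Si](C)(C)C | intermediate
6 | (E)-(9-chloro-6-methylnon-5-en-1-yn-1-yl)trimethylsilane | ClCCC/C(C)=C/CCC#C[Si](C)(C)C | intermediate
7 | isobutyronitrile (2-methylpropanenitrile) | CC(C)C#N | starting material
8 | 2-lithio-2-methylpropanenitrile (lithiated isobutyronitrile) | [Li]C(C)(C)C#N | intermediate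
9 | (E)-2,2,6-trimethyl-11-(trimethylsilyl)undec-6-en-10-ynenitrile | N#CC(C)(C)CCC/C(C)=C/CCC#C[Si](C)(C)C | intermediate
10 | 2,2-dimethyl-5-{(2R,3R)-2-methyl-3-[4-(trimethylsilyl)but-3-yn-1-yl]oxiran-2-yl}pentanenitrile | N#CC(C)(C)CCC[C@@]1(C)O[C@@H]1CCC#C[Si](C)(C)C | intermediate
11 | 5-[(2R,3R)-3-(but-3-yn-1-yl)-2-methyloxiran-2-yl]-2,2-dimethylpentanenitrile | N#CC(C)(C)CCC[C@@]1(C)O[C@@H]1CCC#C | intermediate
12 | N-(diisobutylalumanyl)imine of 5-[(2R,3R)-3-(but-3-yn-1-yl)-2-methyloxiran-2-yl]-2,2-dimethylpentanal | CC(C)C[Al](CC(C)C)N=CC(C)(C)CCC[C@@]1(C)O[C@@H]1CCC#C | intermediate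
13 | 5-[(2R,3R)-3-(but-3-yn-1-yl)-2-methyloxiran-2-yl]-2,2-dimethylpentanal | O=CC(C)(C)CCC[C@@]1(C)O[C@@H]1CCC#C | intermediate
14 | methylzinc (1R,4E,11R)-4,7,7,11-tetramethyl-12-oxabicyclo[9.1.0]dodec-4-en-6-olate (both C6 epimers) | C[Zn]OC1/C=C(\C)CC[C@H]2O[C@]2(C)CCCC1(C)C | intermediate
15 | (1R,4E,11R)-4,7,7,11-tetramethyl-12-oxabicyclo[9.1.0]dodec-4-en-6-ol (both C6 epimers) | OC1/C=C(\C)CC[C@H]2O[C@]2(C)CCCC1(C)C | intermediate
16 | (1R,4E,11R)-4,7,7,11-tetramethyl-12-oxabicyclo[9.1.0]dodec-4-en-6-one | O=C1/C=C(\C)CC[C@H]2O[C@]2(C)CCCC1(C)C | intermediate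
17 | 2-{[(1R,4E,6S,11R)-4,7,7,11-tetramethyl-12-oxabicyclo[9.1.0]dodec-4-en-6-yl]oxy}-1,3,2-benzodioxaborole | c1ccc2OB(O[C@H]3/C=C(\C)CC[C@H]4O[C@]4(C)CCCC3(C)C)Oc2c1 | intermediate
18 | (1R,4E,6S,11R)-4,7,7,11-tetramethyl-12-oxabicyclo[9.1.0]dodec-4-en-6-ol | O[C@H]1/C=C(\C)CC[C@H]2O[C@]2(C)CCCC1(C)C | intermediate
19 | 4-methoxybenzoyl chloride | COc1ccc(C(=O)Cl)cc1 | starting material
20 | (1R,4E,6S,11R)-4,7,7,11-tetramethyl-12-oxabicyclo[9.1.0]dodec-4-en-6-yl 4-methoxybenzoate | COc1ccc(C(=O)O[C@H]2/C=C(\C)CC[C@H]3O[C@]3(C)CCCC2(C)C)cc1 | target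

**Totals and risks**

Total step count: 10. Longest linear sequence: 10 steps (from 1 to 20; 4, 7 and 19 enter as commercial reagents).

Steps most likely to fail:

Step 7 (Proposed new method). At zerovalent nickel the terminal alkyne may oligomerize, the ring may close in the exo sense at C3, or the hindered neopentyl aldehyde may be too slow in the oxidative coupling, so that no eleven-membered ring forms. The fallback uses known chemistry, sets out from 6 and comes back at 15: the methyl group and the alkene geometry are put in before ring closure, and the C1–C2 bond is then made by a Nozaki–Hiyama–Kishi macrocyclization. Protodesilylation of 6 (K2CO3, MeOH) would give (E)-9-chloro-6-methylnon-5-en-1-yne F1. A second Negishi carboalumination–iodination (Me3Al, Cp2ZrCl2; then I2) would give (1E,5E)-9-chloro-1-iodo-2,6-dimethylnona-1,5-diene F2. Alkylation of 8 with F2 would give (6E,10E)-11-iodo-2,2,6,10-tetramethylundeca-6,10-dienenitrile F3. Shi epoxidation, which should select the electron-rich C6=C7 alkene over the iodoalkene, would give 5-{(2R,3R)-3-[(E)-4-iodo-3-methylbut-3-en-1-yl]-2-methyloxiran-2-yl}-2,2-dimethylpentanenitrile F4. Reduction with i-Bu2AlH would give 5-{(2R,3R)-3-[(E)-4-iodo-3-methylbut-3-en-1-yl]-2-methyloxiran-2-yl}-2,2-dimethylpentanal F5. CrCl2 with catalytic NiCl2 in DMSO at high dilution would then close the ring with retention of the E geometry and return to 15.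

Step 9. Facial selectivity may be poor or reversed, because both groups flanking the carbonyl are bulky (quaternary C11 and a β,β-disubstituted alkene) and the ring conformation adds its own bias to that of the catalyst. The fallback sets out from 16 and comes back at 18; it replaces reagent control by substrate control with recycling. Luche reduction (NaBH4, CeCl3·7H2O, MeOH, −78 °C) would give both C1 epimers. Compound 18 would be separated by chromatography from (1R,4E,6R,11R)-4,7,7,11-tetramethyl-12-oxabicyclo[9.1.0]dodec-4-en-6-ol F6, and F6 would be re-oxidized to 16 with Dess–Martin periodinane and reduced again.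

Step 6. The aluminium hydride may open the trisubstituted epoxide, or reduction of the hindered tertiary nitrile may stay incomplete at the low temperature that the epoxide requires. The fallback sets out from 9 and comes back at 13; the nitrile is reduced before the epoxide exists and the carbon is carried as an alcohol through the epoxidation. Reduction of 9 with i-Bu2AlH and hydrolysis would give (E)-2,2,6-trimethyl-11-(trimethylsilyl)undec-6-en-10-ynal F7. Treatment with NaBH4 and K2CO3 in MeOH would reduce the aldehyde and remove the silyl group to give (E)-2,2,6-trimethylundec-6-en-10-yn-1-ol F8. Shi epoxidation would give 5-[(2R,3R)-3-(but-3-yn-1-yl)-2-methyloxiran-2-yl]-2,2-dimethylpentan-1-ol F9. Buffered Dess–Martin oxidation would then give 13.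

**Further compounds**

F1 | step 7 | (E)-9-chloro-6-methylnon-5-en-1-yne | ClCCC/C(C)=C/CCC#C
F2 | step 7 | (1E,5E)-9-chloro-1-iodo-2,6-dimethylnona-1,5-diene | ClCCC/C(C)=C/CC/C(C)=C/I
F3 | step 7 | (6E,10E)-11-iodo-2,2,6,10-tetramethylundeca-6,10-dienenitrile | N#CC(C)(C)CCC/C(C)=C/CC/C(C)=C/I
F4 | step 7 | 5-{(2R,3R)-3-[(E)-4-iodo-3-methylbut-3-en-1-yl]-2-methyloxiran-2-yl}-2,2-dimethylpentanenitrile | N#CC(C)(C)CCC[C@@]1(C)O[C@@H]1CC/C(C)=C/I
F5 | step 7 | 5-{(2R,3R)-3-[(E)-4-iodo-3-methylbut-3-en-1-yl]-2-methyloxiran-2-yl}-2,2-dimethylpentanal | O=CC(C)(C)CCC[C@@]1(C)O[C@@H]1CC/C(C)=C/I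
F6 | step 9 | (1R,4E,6R,11R)-4,7,7,11-tetramethyl-12-oxabicyclo[9.1.0]dodec-4-en-6-ol | O[C@@H]1/C=C(\C)CC[C@H]2O[C@]2(C)CCCC1(C)C
F7 | step 6 | (E)-2,2,6-trimethyl-11-(trimethylsilyl)undec-6-en-10-ynal | O=CC(C)(C)CCC/C(C)=C/CCC#C[Si](C)(C)C
F8 | step 6 | (E)-2,2,6-trimethylundec-6-en-10-yn-1-ol | OCC(C)(C)CCC/C(C)=C/CCC#C
F9 | step 6 | 5-[(2R,3R)-3-(but-3-yn-1-yl)-2-methyloxiran-2-yl]-2,2-dimethylpentan-1-ol | OCC(C)(C)CCC[C@@]1(C)O[C@@H]1CCC#C
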